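## Retrosynthetic overview

- Target ⇐ 5-O-benzyl flavonol (hydrogenolysis) ⇐ 5-benzyloxyflavone (C3–O bond by epoxidation of C2=C3 and acid-catalysed opening).
- 5-Benzyloxyflavone ⇐ 5,7,8,3',4',5'-hexamethoxyflavone (chelation-controlled 5-O-demethylation, then benzylation).
- Ring C is the only ring built and is formed last: hexamethoxyflavone ⇐ 2'-hydroxychalcone by oxidative O1–C2 ring closure.
- Key C–C disconnection: C2–C3 of the flavone (the chalcone Cα=Cβ bond) ⇒ 2'-hydroxy-3',4',6'-trimethoxyacetophenone (ring A) + 3,4,5-trimethoxybenzaldehyde (ring B), joined by an intermolecular Claisen–Schmidt aldol condensation.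
- Acetophenone ⇐ 1,2,3,5-tetramethoxybenzene (Friedel–Crafts acetylation with ortho-demethylation) ⇐ 3,4,5-trimethoxyphenol; rings A and B are bought intact.

Assumption: the target has no stereocentre and no stereogenic double bond, so it is one achiral compound and "single enantiomer" sets no further task. Transient chiral intermediates are racemic and are marked as such.

## Route

Step 1
Reactants: 1 3,4,5-trimethoxyphenol
Product: 2 1,2,3,5-tetramethoxybenzene
Conditions: MeI (1.5 equiv), K2CO3 (2 equiv), acetone, reflux, 6 h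
Reagents that add atoms: iodomethane, CI
Why: Williamson ether synthesis; the phenoxide of 1 is the only nucleophile and is methylated by SN2 on iodomethane.

Step 2
Reactants: 2 1,2,3,5-tetramethoxybenzene
Product: 4 2'-hydroxy-3',4',6'-trimethoxyacetophenone, via tetramethoxyacetophenone 3 (not isolated)
Conditions: AcCl (1.5 equiv), AlCl3 (3 equiv), Et2O, 0 °C → rt, 24 h; then ice-cold 2 M HCl
Reagents that add atoms: acetyl chloride, CC(=O)Cl
Why: Friedel–Crafts acylation at one of the two equivalent free positions of 2 gives 3, and AlCl3 then cleaves the chelated ortho-methoxy group that is buttressed by the neighbouring 3'-OMe (twisted out of conjugation, so the more Lewis-basic and more strained one), leaving the unflanked 6'-OMe in place.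

Step 3
Reactants: 4 2'-hydroxy-3',4',6'-trimethoxyacetophenone; 5 3,4,5-trimethoxybenzaldehyde
Product: 7 (E)-2'-hydroxy-3,4,5,3',4',6'-hexamethoxychalcone, via aldol adduct 6 (not isolated)
Conditions: KOH (50% aq., 10 equiv), EtOH, rt, 48 h; then cold 1 M HCl to pH 3
Reagents that add atoms: none
Why: Claisen–Schmidt (crossed aldol) condensation in which only the methyl ketone of 4 can enolise and aldehyde 5 cannot self-condense; the new C–C bond (flavone C2–C3) forms in racemic adduct 6, and E1cB loss of water gives the conjugated, thermodynamically favoured E-enone, erasing the carbinol stereocentre.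

Step 4
Reactants: 7 (E)-2'-hydroxy-3,4,5,3',4',6'-hexamethoxychalcone
Product: 9 5,7,8,3',4',5'-hexamethoxyflavone, via flavanone 8 (not isolated)
Conditions: I2 (10 mol %), DMSO, 130 °C, 3 h; then aq. Na2S2O3
Reagents that add atoms: none
Why: Iodine-catalysed oxidative cyclisation: oxa-Michael closure of the 2'-phenol gives racemic flavanone 8 (the other ortho oxygen is a methyl ether, so only the 5,7,8-pattern can form), α-iodination and loss of HI give the pyrone, and DMSO re-oxidises HI to I2.

Step 5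
Reactants: 9 5,7,8,3',4',5'-hexamethoxyflavone
Product: 10 5-hydroxy-7,8,3',4',5'-pentamethoxyflavone
Conditions: AlCl3 (5 equiv), MeCN, 60 °C, 1.5 h (TLC control); then 2 M HCl, 60 °C, 30 min
Reagents that add atoms: none
Why: Chelation-controlled Lewis-acid ether cleavage: only the 5-OMe can form a six-membered aluminium chelate with the C4 carbonyl, so chloride removes that methyl group while the five non-chelated methyl ethers survive the MeCN-moderated AlCl3.

Step 6
Reactants: 10 5-hydroxy-7,8,3',4',5'-pentamethoxyflavone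
Product: 11 5-benzyloxy-7,8,3',4',5'-pentamethoxyflavone
Conditions: BnBr (1.5 equiv), K2CO3 (3 equiv), DMF, 70 °C, 6 h
Reagents that add atoms: benzyl bromide, BrCc1ccccc1
Why: Williamson ether synthesis on the single phenol; the hydrogen-bonded 5-OH is sluggish but is alkylated cleanly by the reactive benzylic bromide in warm DMF.

Step 7
Reactants: 11 5-benzyloxy-7,8,3',4',5'-pentamethoxyflavone
Product: 13 5-benzyloxy-3-hydroxy-7,8,3',4',5'-pentamethoxyflavone, via 2,3-epoxyflavanone 12 (not isolated)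
Conditions: DMDO (0.07 M in acetone, 3 equiv), CH2Cl2, 0 °C → rt, 16 h; evaporate; then p-TsOH·H2O (10 mol %), CH2Cl2, rt, 1 h
Reagents that add atoms: dimethyldioxirane (DMDO), CC1(C)OO1
Why: Electrophilic dioxirane epoxidation of the enol-ether-like C2=C3 bond gives racemic epoxide 12, which under acid catalysis opens at C2 to the oxocarbenium ion and loses H-3 to give the 3-hydroxychromone, erasing both stereocentres.

Step 8
Reactants: 13 5-benzyloxy-3-hydroxy-7,8,3',4',5'-pentamethoxyflavone
Product: 14 3,5-dihydroxy-7,8,3',4',5'-pentamethoxyflavone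
Conditions: H2 (1 atm), 10% Pd/C, EtOAc–MeOH 1:1, rt, 2 h
Reagents that add atoms: none
Why: Catalytic hydrogenolysis of the benzyl ether; the aryl methyl ethers and the vinylogous-ester C2=C3 bond of the chromone are inert at 1 atm and room temperature, and no stereocentre is present.

## Compound list

1 | 3,4,5-trimethoxyphenol | COc1cc(O)cc(OC)c1OC | starting material
2 | 1,2,3,5-tetramethoxybenzene | COc1cc(OC)c(OC)c(OC)c1 | intermediate
3 | 1-(2,3,4,6-tetramethoxyphenyl)ethanone (2',3',4',6'-tetramethoxyacetophenone; formed in the flask, not isolated) | CC(=O)c1c(OC)cc(OC)c(OC)c1OC | intermediate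
4 | 1-(2-hydroxy-3,4,6-trimethoxyphenyl)ethanone (2'-hydroxy-3',4',6'-trimethoxyacetophenone) | CC(=O)c1c(OC)cc(OC)c(OC)c1O | intermediate
5 | 3,4,5-trimethoxybenzaldehyde | COc1cc(C=O)cc(OC)c1OC | starting material
6 | 3-hydroxy-1-(2-hydroxy-3,4,6-trimethoxyphenyl)-3-(3,4,5-trimethoxyphenyl)propan-1-one (aldol adduct, racemic, not isolated) | COc1cc(C(O)CC(=O)c2c(OC)cc(OC)c(OC)c2O)cc(OC)c1OC | intermediate
7 | (E)-1-(2-hydroxy-3,4,6-trimethoxyphenyl)-3-(3,4,5-trimethoxyphenyl)prop-2-en-1-one (chalcone, E double bond) | COc1cc(/C=C/C(=O)c2c(OC)cc(OC)c(OC)c2O)cc(OC)c1OC | intermediate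
8 | 5,7,8-trimethoxy-2-(3,4,5-trimethoxyphenyl)chroman-4-one (flavanone, racemic at C2, not isolated) | COc1cc(C2CC(=O)c3c(OC)cc(OC)c(OC)c3O2)cc(OC)c1OC | intermediate
9 | 5,7,8-trimethoxy-2-(3,4,5-trimethoxyphenyl)-4H-chromen-4-one (5,7,8,3',4',5'-hexamethoxyflavone) | COc1cc(-c2cc(=O)c3c(OC)cc(OC)c(OC)c3o2)cc(OC)c1OC | intermediate
10 | 5-hydroxy-7,8-dimethoxy-2-(3,4,5-trimethoxyphenyl)-4H-chromen-4-one | COc1cc(-c2cc(=O)c3c(O)cc(OC)c(OC)c3o2)cc(OC)c1OC | intermediate
11 | 5-(benzyloxy)-7,8-dimethoxy-2-(3,4,5-trimethoxyphenyl)-4H-chromen-4-one | COc1cc(-c2cc(=O)c3c(OCc4ccccc4)cc(OC)c(OC)c3o2)cc(OC)c1OC | intermediate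
12 | 5-(benzyloxy)-2,3-epoxy-7,8-dimethoxy-2-(3,4,5-trimethoxyphenyl)chroman-4-one (cis-fused flavone 2,3-epoxide, racemic, not isolated) | COc1cc(C23OC2C(=O)c2c(OCc4ccccc4)cc(OC)c(OC)c2O3)cc(OC)c1OC | intermediate
13 | 5-(benzyloxy)-3-hydroxy-7,8-dimethoxy-2-(3,4,5-trimethoxyphenyl)-4H-chromen-4-one | COc1cc(-c2oc3c(OC)c(OC)cc(OCc4ccccc4)c3c(=O)c2O)cc(OC)c1OC | intermediate
14 | 3,5-dihydroxy-7,8-dimethoxy-2-(3,4,5-trimethoxyphenyl)-4H-chromen-4-one (3,5-dihydroxy-7,8,3',4',5'-pentamethoxyflavone, achiral) | COc1cc(-c2oc3c(OC)c(OC)cc(O)c3c(=O)c2O)cc(OC)c1OC | target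

## Step count and risks

Total step count: 8. Longest linear sequence: 8 steps (1 → 14); aldehyde 5 is bought.

The three steps most likely to fail:

**Step 2 (which ortho-methoxy group is cleaved).** If the isomeric phenol or a mixture forms, the fallback sets out from 2 and comes back at 4. Compound 2 is acetylated as before, but the ether cleavage is pushed past the selective stage (AcCl, AlCl3 4 equiv, CH2Cl2, 0 °C then reflux). Both methoxy groups ortho to the ketone are then removed, giving 1-(2,6-dihydroxy-3,4-dimethoxyphenyl)ethanone F1 whatever the order of cleavage. One methylation (MeI 1.0 equiv, K2CO3, acetone, rt) then goes to the 6-OH, which has a ring hydrogen as neighbour. The 2-OH, wedged between the acetyl group and the 3-OMe and held in the stronger hydrogen bond, stays free, and this gives 4.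

**Step 5 (over-demethylation at O8 or O4' of the hexamethoxyflavone).** The fallback sets out from 4 and comes back at 11; it moves the oxygen differentiation to the acetophenone stage so that the flavone never meets a Lewis acid.
- The chelated phenol of 4 is blocked with TsCl (K2CO3, acetone, reflux) to give 2-acetyl-3,5,6-trimethoxyphenyl 4-methylbenzenesulfonate F2.
- The one remaining methoxy group ortho to the ketone is cleaved with BCl3 (CH2Cl2, 0 °C) to give 2-acetyl-3-hydroxy-5,6-dimethoxyphenyl 4-methylbenzenesulfonate F3.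
- Benzylation (BnBr, K2CO3, DMF, 60 °C) gives 2-acetyl-3-(benzyloxy)-5,6-dimethoxyphenyl 4-methylbenzenesulfonate F4.
- Hydrolysis of the sulfonate (KOH, MeOH–H2O, reflux) frees 1-[6-(benzyloxy)-2-hydroxy-3,4-dimethoxyphenyl]ethanone F5.
- Claisen–Schmidt condensation of F5 with 5 (KOH, EtOH, rt) gives (E)-1-[6-(benzyloxy)-2-hydroxy-3,4-dimethoxyphenyl]-3-(3,4,5-trimethoxyphenyl)prop-2-en-1-one F6.
- Oxidative cyclisation (I2 10 mol %, DMSO, 130 °C) gives 11 directly, so steps 5 and 6 are not needed. Any material that loses its benzyl group here is compound 10 and goes back through step 6.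

**Step 7 (DMDO epoxidation: slow C2=C3 oxidation, competing oxidation of the electron-rich rings or of the benzylic CH2).** The fallback sets out from 11 and comes back at 13; it replaces electrophilic oxidation by a carbanion route. C3 is lithiated with LiN(iPr)2 (1.5 equiv, THF, −78 °C) and the anion is trapped with B(OMe)3 to give dimethyl [5-(benzyloxy)-7,8-dimethoxy-4-oxo-2-(3,4,5-trimethoxyphenyl)-4H-chromen-3-yl]boronate F7, which is not isolated. Oxidation of the C–B bond (AcOH, 30% H2O2, 0 °C → rt) gives 13.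

## Further compounds

F1 | step 2 | 1-(2,6-dihydroxy-3,4-dimethoxyphenyl)ethanone | CC(=O)c1c(O)cc(OC)c(OC)c1O
F2 | step 5 | 2-acetyl-3,5,6-trimethoxyphenyl 4-methylbenzenesulfonate | CC(=O)c1c(OC)cc(OC)c(OC)c1OS(=O)(=O)c1ccc(C)cc1
F3 | step 5 | 2-acetyl-3-hydroxy-5,6-dimethoxyphenyl 4-methylbenzenesulfonate | CC(=O)c1c(O)cc(OC)c(OC)c1OS(=O)(=O)c1ccc(C)cc1
F4 | step 5 | 2-acetyl-3-(benzyloxy)-5,6-dimethoxyphenyl 4-methylbenzenesulfonate | CC(=O)c1c(OCc2ccccc2)cc(OC)c(OC)c1OS(=O)(=O)c1ccc(C)cc1
F5 | step 5 | 1-[6-(benzyloxy)-2-hydroxy-3,4-dimethoxyphenyl]ethanone | CC(=O)c1c(OCc2ccccc2)cc(OC)c(OC)c1O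
F6 | step 5 | (E)-1-[6-(benzyloxy)-2-hydroxy-3,4-dimethoxyphenyl]-3-(3,4,5-trimethoxyphenyl)prop-2-en-1-one | COc1cc(/C=C/C(=O)c2c(OCc3ccccc3)cc(OC)c(OC)c2O)cc(OC)c1OC
F7 | step 7 | dimethyl [5-(benzyloxy)-7,8-dimethoxy-4-oxo-2-(3,4,5-trimethoxyphenyl)-4H-chromen-3-yl]boronate | COB(OC)c1c(-c2cc(OC)c(OC)c(OC)c2)oc2c(OC)c(OC)cc(OCc3ccccc3)c2c1=O
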